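**Strategy.** The route rests on cutting the C2–C3 bond of the dihydrofuran. The two ring stereocentres, C2 (attached to O1 and ring B) and C3 (attached to ring C), are neighbours, both benzylic and cis. Once the ring is opened, the CH2 of an O1–CH2–ring B ether stands in a 1,5 relationship to C3 on ring A. A rhodium carbene raised at C3 from a diaryldiazomethane should insert into one of those C–H bonds. This closes the five-membered oxygen ring and fixes both stereocentres in one catalytic enantioselective operation. The precursor is a benzyl-protected diaryldiazomethane whose diazo carbon is flanked on ring A by the 4-(benzyloxy)benzyl ether and by bromine. Bromine later accepts the arylethynyl arm, and one neutral hydrogenation completes the target.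

Key step: step 9

Numbering: benzofuran numbering is used. Ring A is the benzo ring, ring B the aryl group at C2, ring C the aryl group at C3, and ring D the aryl group of the C4 side chain.

Assumption: the (R)-PTAD ligand set is taken to deliver the (2S,3R) product; the sense of induction should be checked on the bromide from the key step by anomalous-dispersion X-ray analysis, and the mirror-image catalyst Rh2(S-PTAD)4 would be substituted if it proves opposite.

**Route**

Step 1
Reactants: 1 5-bromoresorcinol
Product: 3 2-bromo-4,6-dihydroxybenzaldehyde, via aryl iminium chloride 2 (not isolated)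
Conditions: POCl3 (1.3 equiv), DMF, 0 °C to rt; then H2O, 50 °C
Reagents that add atoms: N,N-dimethylformamide CN(C)C=O; water O
Why: Vilsmeier–Haack formylation, in which both hydroxy groups activate the carbon para to one of them and ortho to the other (next to Br), the usual site of attack in 5-substituted resorcinols, and water then hydrolyses iminium salt 2 together with any O-formyl or O-phosphoryl groups.

Step 2
Reactants: 3 2-bromo-4,6-dihydroxybenzaldehyde
Product: 4 4-(benzyloxy)-2-bromo-6-hydroxybenzaldehyde
Conditions: BnBr (1.0 equiv), NaHCO3 (1.2 equiv), MeCN, 75 °C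
Reagents that add atoms: benzyl bromide BrCc1ccccc1
Why: Regioselective Williamson ether synthesis, in which the weak base ionises only the free and more acidic 4-OH (para to CHO) while the 6-OH is held in a hydrogen bond to the coplanar aldehyde oxygen and should stay unalkylated with one equivalent of halide.

Step 3
Reactants: 4 4-(benzyloxy)-2-bromo-6-hydroxybenzaldehyde; 5 4-(benzyloxy)benzyl chloride
Product: 6 4-(benzyloxy)-2-{[4-(benzyloxy)benzyl]oxy}-6-bromobenzaldehyde
Conditions: K2CO3 (2 equiv), DMF, 60 °C
Reagents that add atoms: none
Why: Williamson ether synthesis under stronger conditions, in which K2CO3 in warm DMF breaks the chelate and the phenoxide displaces the reactive para-alkoxybenzylic chloride, bringing in C2 and ring B of the target.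

Step 4
Reactants: 1 5-bromoresorcinol
Product: 7 1,3-bis(benzyloxy)-5-bromobenzene
Conditions: BnBr (2.2 equiv), K2CO3 (3 equiv), DMF, 50 °C
Reagents that add atoms: benzyl bromide BrCc1ccccc1
Why: Exhaustive Williamson ether synthesis of a simple resorcinol, which supplies the ring C building block already in its final protected form from the same starting material.

Step 5
Reactants: 7 1,3-bis(benzyloxy)-5-bromobenzene; 6 4-(benzyloxy)-2-{[4-(benzyloxy)benzyl]oxy}-6-bromobenzaldehyde
Product: 9 racemic [4-(benzyloxy)-2-{[4-(benzyloxy)benzyl]oxy}-6-bromophenyl][3,5-bis(benzyloxy)phenyl]methanol, via arylmagnesium bromide 8 (not isolated)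
Conditions: 7, Mg turnings, THF, 50 °C; then 6, THF, 0 °C; sat. aq. NH4Cl
Reagents that add atoms: none
Why: Grignard addition, in which arylmagnesium bromide 8 adds to the aldehyde far faster than it can exchange with the aryl bromide of 6 at 0 °C, and the carbinol centre forms racemic, which does not matter because the next step removes it.

Step 6
Reactants: 9 racemic diaryl carbinol
Product: 10 [4-(benzyloxy)-2-{[4-(benzyloxy)benzyl]oxy}-6-bromophenyl][3,5-bis(benzyloxy)phenyl]methanone
Conditions: activated MnO2 (15 equiv), CH2Cl2, rt
Reagents that add atoms: none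
Why: MnO2 oxidation of a doubly benzylic, electron-rich alcohol runs under neutral conditions that spare the benzyl ethers and the aryl bromide and avoid ionisation of the acid-sensitive benzhydrol.

Step 7
Reactants: 10 diaryl ketone
Product: 11 hydrazone of 10 (E/Z mixture)
Conditions: N2H4·H2O (30 equiv), AcOH (cat.), n-BuOH, 120 °C, sealed vessel, argon
Reagents that add atoms: hydrazine (as hydrate) NN
Why: Hydrazone condensation, for which a large excess of the small nucleophile with acid catalysis and heat is chosen because Br and the ether of ring A shield the carbonyl group, while the same crowding blocks azine formation, uncatalysed displacement of Br from the electron-rich ring should be slow, and the E/Z mixture is of no consequence.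

Step 8
Reactants: 11 hydrazone
Product: 12 [2-bromo-4-(benzyloxy)-6-{[4-(benzyloxy)benzyl]oxy}phenyl][3,5-bis(benzyloxy)phenyl]diazomethane
Conditions: activated MnO2 (8 equiv), CH2Cl2, 0 °C to rt, dark; filter, concentrate below 20 °C
Reagents that add atoms: none
Why: Dehydrogenation of an N-unsubstituted diaryl hydrazone with MnO2 is the standard mild entry to diaryldiazomethanes, and the two ortho substituents should stabilise 12 enough for filtration and use on the same day.

Step 9
Reactants: 12 diaryldiazomethane
Product: 13 (2S,3R)-6-(benzyloxy)-2-[4-(benzyloxy)phenyl]-3-[3,5-bis(benzyloxy)phenyl]-4-bromo-2,3-dihydro-1-benzofuran (cis)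
Conditions: Rh2(R-PTAD)4 (1 mol%), CH2Cl2/MeCN (1:1), 0 °C to rt, 12 added slowly; chromatography on Et3N-deactivated silica
Reagents that add atoms: none
Why: The diazo carbon of 12 binds to an axial site of the divalent rhodium dimer, N2 departs, and the doubly aryl-stabilised carbene at C3 pulls hydrogen with hydridic character from the O1–CH2 group while the C2–C3 bond forms in the same asynchronous event, after which the catalyst is released. The closest known reaction type is the enantioselective intramolecular C–H insertion of donor/donor (diaryl) rhodium carbenes into benzyl aryl ethers, an established entry to cis-2,3-diaryl-2,3-dihydrobenzofurans. The only ring closed, O1–C2–C3–C3a–C7a, forms by 1,5-insertion, the geometrically preferred mode for such carbenes. C3 is fixed by the carbene face that the chiral carboxylate wall leaves open, and C2 by which of the two enantiotopic ether hydrogens can be presented to that face, the compact transition state keeping rings B and C on the same side so that the kinetic cis isomer should result. The step needs site selectivity among many benzylic ether C–H bonds, and the substrate secures it because only the ortho ether can reach C3, its C–H bonds are the most hydridic (O1 plus the para-oxygenated ring B), the other ortho position carries Br and no hydrogen, and the four OCH2Ph groups are too remote or wrongly placed on their rings to reach the carbene. The two ortho groups also twist ring A out of conjugation, which should hold the ether over the vacant carbene orbital and hinder bimolecular azine formation.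

Step 10
Reactants: 13 cis bromide; 14 1-(benzyloxy)-4-ethynylbenzene
Product: 15 (2S,3R)-6-(benzyloxy)-2-[4-(benzyloxy)phenyl]-4-{[4-(benzyloxy)phenyl]ethynyl}-3-[3,5-bis(benzyloxy)phenyl]-2,3-dihydro-1-benzofuran
Conditions: 14 (1.5 equiv), PdCl2(MeCN)2 (5 mol%), XPhos (15 mol%), Cs2CO3 (2.5 equiv), 1,4-dioxane, 80 °C
Reagents that add atoms: none
Why: Copper-free Sonogashira coupling, in which the bulky electron-rich phosphine lets zerovalent palladium insert into the C4–Br bond beside the C3 substituent, the slim alkyne tolerates the crowding, and neither C2–H nor C3–H is acidic enough for carbonate to epimerise while all phenols are capped.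

Step 11
Reactants: 15 alkyne pentabenzyl ether
Product: 16 5-[(2S,3R)-6-hydroxy-2-(4-hydroxyphenyl)-4-[2-(4-hydroxyphenyl)ethyl]-2,3-dihydro-1-benzofuran-3-yl]benzene-1,3-diol (target)
Conditions: H2 (1 atm), 10% Pd/C, EtOAc/MeOH (1:1), rt, stopped as soon as debenzylation is complete
Reagents that add atoms: none
Why: Heterogeneous catalytic hydrogenation and hydrogenolysis, in which the diarylalkyne is saturated and the five unhindered primary benzyl aryl ethers should be cleaved at 1 atm faster than the secondary, cis-flanked C2–O1 bond of the ring, with no acid or base present that could epimerise C2 or C3.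

**Compound list**

1 | 5-bromoresorcinol | Oc1cc(O)cc(Br)c1 | starting material
2 | [(2-bromo-4,6-dihydroxyphenyl)methylidene]dimethylammonium chloride | C[N+](C)=Cc1c(O)cc(O)cc1Br.[Cl-] | intermediate
3 | 2-bromo-4,6-dihydroxybenzaldehyde | O=Cc1c(O)cc(O)cc1Br | intermediate
4 | 4-(benzyloxy)-2-bromo-6-hydroxybenzaldehyde | O=Cc1c(O)cc(OCc2ccccc2)cc1Br | intermediate
5 | 4-(benzyloxy)benzyl chloride | ClCc1ccc(OCc2ccccc2)cc1 | starting material
6 | 4-(benzyloxy)-2-{[4-(benzyloxy)benzyl]oxy}-6-bromobenzaldehyde | O=Cc1c(Br)cc(OCc2ccccc2)cc1OCc1ccc(OCc2ccccc2)cc1 | intermediate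
7 | 1,3-bis(benzyloxy)-5-bromobenzene | Brc1cc(OCc2ccccc2)cc(OCc2ccccc2)c1 | intermediate
8 | 3,5-bis(benzyloxy)phenylmagnesium bromide | Br[Mg]c1cc(OCc2ccccc2)cc(OCc2ccccc2)c1 | intermediate
9 | racemic [4-(benzyloxy)-2-{[4-(benzyloxy)benzyl]oxy}-6-bromophenyl][3,5-bis(benzyloxy)phenyl]methanol | OC(c1cc(OCc2ccccc2)cc(OCc2ccccc2)c1)c1c(Br)cc(OCc2ccccc2)cc1OCc1ccc(OCc2ccccc2)cc1 | intermediate
10 | [4-(benzyloxy)-2-{[4-(benzyloxy)benzyl]oxy}-6-bromophenyl][3,5-bis(benzyloxy)phenyl]methanone | O=C(c1cc(OCc2ccccc2)cc(OCc2ccccc2)c1)c1c(Br)cc(OCc2ccccc2)cc1OCc1ccc(OCc2ccccc2)cc1 | intermediate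
11 | hydrazone of 10 (E/Z mixture) | NN=C(c1cc(OCc2ccccc2)cc(OCc2ccccc2)c1)c1c(Br)cc(OCc2ccccc2)cc1OCc1ccc(OCc2ccccc2)cc1 | intermediate
12 | [2-bromo-4-(benzyloxy)-6-{[4-(benzyloxy)benzyl]oxy}phenyl][3,5-bis(benzyloxy)phenyl]diazomethane | [N-]=[N+]=C(c1cc(OCc2ccccc2)cc(OCc2ccccc2)c1)c1c(Br)cc(OCc2ccccc2)cc1OCc1ccc(OCc2ccccc2)cc1 | intermediate
13 | (2S,3R)-6-(benzyloxy)-2-[4-(benzyloxy)phenyl]-3-[3,5-bis(benzyloxy)phenyl]-4-bromo-2,3-dihydro-1-benzofuran (cis) | Brc1cc(OCc2ccccc2)cc2c1[C@@H](c1cc(OCc3ccccc3)cc(OCc3ccccc3)c1)[C@@H](c1ccc(OCc3ccccc3)cc1)O2 | intermediate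
14 | 1-(benzyloxy)-4-ethynylbenzene | C#Cc1ccc(OCc2ccccc2)cc1 | starting material
15 | (2S,3R)-6-(benzyloxy)-2-[4-(benzyloxy)phenyl]-4-{[4-(benzyloxy)phenyl]ethynyl}-3-[3,5-bis(benzyloxy)phenyl]-2,3-dihydro-1-benzofuran | C(#Cc1ccc(OCc2ccccc2)cc1)c1cc(OCc2ccccc2)cc2c1[C@@H](c1cc(OCc3ccccc3)cc(OCc3ccccc3)c1)[C@@H](c1ccc(OCc3ccccc3)cc1)O2 | intermediate
16 | 5-[(2S,3R)-6-hydroxy-2-(4-hydroxyphenyl)-4-[2-(4-hydroxyphenyl)ethyl]-2,3-dihydro-1-benzofuran-3-yl]benzene-1,3-diol | Oc1ccc(CCc2cc(O)cc3c2[C@@H](c2cc(O)cc(O)c2)[C@@H](c2ccc(O)cc2)O3)cc1 | target

**Step count and risks**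

Total step count: 11. Longest linear sequence: 10 (steps 1, 2, 3, 5, 6, 7, 8, 9, 10, 11). Step 4 is a one-step side branch.

The three steps most likely to fail are these.

Step 7 (hydrazone formation). The condensation may stall because attack at the carbonyl carbon is blocked on both sides by Br and the ether of ring A. Long heating may also start ring closure of the hydrazone nitrogen onto the carbon that bears Br. The fallback sets out from ketone 10. The carbonyl group is first exchanged for the far more electrophilic thiocarbonyl group with Lawesson's reagent (toluene, 100 °C) to give the diaryl thioketone F1. Hydrazine hydrate in THF/EtOH at room temperature should then displace sulfur as H2S, and the route is rejoined at hydrazone 11.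

Step 9 (key step). Nitrogen loss at the crowded diazo carbon may be slow in the narrow pocket of the chiral catalyst. Uncatalysed decomposition, azine formation or poor facial selectivity would then lower the enantiomeric purity. The fallback sets out from 12 and gives up absolute control by the catalyst. A bulky achiral carboxylate, Rh2(O2CCPh3)4 (CH2Cl2, rt), belongs to a catalyst type that favours the cis isomer in this kind of insertion. It should give the racemic cis product, that is 13 together with its (2R,3S) mirror image F2. Preparative supercritical-fluid chromatography on a polysaccharide chiral phase separates the two, and the route is rejoined at 13.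

Step 11 (final hydrogenation). Once ring B is unmasked, reductive cleavage of the ring C2–O1 bond, itself a benzylic aryl ether, may compete with removal of the last benzyl groups. The fallback sets out from 15 and separates the two tasks. Hydrogenation over Pd/C poisoned with pyridine (EtOAc, 1 atm), which spares phenolic benzyl ethers, should saturate only the alkyne and give the saturated pentabenzyl ether F3. The benzyl groups are then removed without hydrogen by BCl3 with pentamethylbenzene as cation trap (CH2Cl2, −78 °C, quenched cold to limit Lewis-acid epimerisation). This leads directly to target 16.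

**Further compounds**

F1 | step 7 | [4-(benzyloxy)-2-{[4-(benzyloxy)benzyl]oxy}-6-bromophenyl][3,5-bis(benzyloxy)phenyl]methanethione | S=C(c1cc(OCc2ccccc2)cc(OCc2ccccc2)c1)c1c(Br)cc(OCc2ccccc2)cc1OCc1ccc(OCc2ccccc2)cc1
F2 | step 9 | (2R,3S)-6-(benzyloxy)-2-[4-(benzyloxy)phenyl]-3-[3,5-bis(benzyloxy)phenyl]-4-bromo-2,3-dihydro-1-benzofuran (enantiomer of 13) | Brc1cc(OCc2ccccc2)cc2c1[C@H](c1cc(OCc3ccccc3)cc(OCc3ccccc3)c1)[C@H](c1ccc(OCc3ccccc3)cc1)O2
F3 | step 11 | (2S,3R)-6-(benzyloxy)-2-[4-(benzyloxy)phenyl]-4-{2-[4-(benzyloxy)phenyl]ethyl}-3-[3,5-bis(benzyloxy)phenyl]-2,3-dihydro-1-benzofuran | C(Cc1ccc(OCc2ccccc2)cc1)c1cc(OCc2ccccc2)cc2c1[C@@H](c1cc(OCc3ccccc3)cc(OCc3ccccc3)c1)[C@@H](c1ccc(OCc3ccccc3)cc1)O2
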